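**Retrosynthetic overview**
- Target 21 comes from its nona-O-benzyl ether 20 by one global hydrogenolysis.
- The strategy rests on the adjacent pair C2 of the dihydrobenzofuran (bonded to O1) and the exocyclic methine C-alpha (bonded to the 3,4-dihydroxyphenyl ring and to catechin C8). The O1–C2 bond and the C-alpha–aryl bond are made together by Pd-catalysed anti-oxyarylation of the E alkene of phenol 15 with aryl triflate 19; the 2S,alpha-R pair is the anti adduct.
- 15 comes from Suzuki coupling of E-alkenyl boronate 9 with 8-bromo-penta-O-benzylcatechin 13, then desilylation. 9 is built from phloroglucinol by Claisen rearrangement and cross-metathesis; 13 from (+)-catechin.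
- Ring order: both benzene systems and the catechin pyran ring are purchased; the dihydrofuran ring is the only ring made, in the penultimate step.

Key step: step 14

Remark: the flavan unit is numbered as in catechin (O1, C2, C3, C4, C8) and the exocyclic diarylmethine carbon is called C-alpha. A triisopropylsilyl ether is used for the phenol because it should survive the aqueous phosphate of the coupling step.

**Route**

Step 1
Reactants: 1 phloroglucinol
Product: 2 1,3,5-tris(benzyloxy)benzene
Conditions: BnBr (3.3 equiv), K2CO3, DMF, rt to 60 °C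
Reagents that add atoms: benzyl bromide, BrCc1ccccc1
Why: Williamson etherification of all three phenols, where carbonate in a dipolar aprotic solvent should favour O- over C-benzylation of the phloroglucinol nucleus.

Step 2
Reactants: 2 1,3,5-tris(benzyloxy)benzene
Product: 3 3,5-bis(benzyloxy)phenol
Conditions: NaSEt (1.3 equiv), DMF, 125 °C; then aq HCl
Reagents that add atoms: none
Why: SN2 dealkylation by thiolate at one benzylic carbon, which should stop after one ether because the phenoxide formed deactivates the remaining two toward loss of a second phenoxide.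

Step 3
Reactants: 3 3,5-bis(benzyloxy)phenol; 4 allyl bromide
Product: 5 1-(allyloxy)-3,5-bis(benzyloxy)benzene
Conditions: K2CO3, acetone, reflux
Reagents that add atoms: none
Why: Williamson O-allylation of the single free phenol.

Step 4
Reactants: 5 1-(allyloxy)-3,5-bis(benzyloxy)benzene
Product: 6 2-allyl-3,5-bis(benzyloxy)phenol
Conditions: N,N-diethylaniline, 190 °C
Reagents that add atoms: none
Why: aromatic Claisen rearrangement ([3,3]-sigmatropic shift, then rearomatisation), which can give only one regioisomer because the two ortho positions are equivalent.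

Step 5
Reactants: 6 2-allyl-3,5-bis(benzyloxy)phenol
Product: 7 [2-allyl-3,5-bis(benzyloxy)phenoxy]triisopropylsilane
Conditions: iPr3SiCl, imidazole, DMF, rt
Reagents that add atoms: triisopropylsilyl chloride, CC(C)[Si](Cl)(C(C)C)C(C)C
Why: standard silylation of a phenol, masking the acidic OH during metathesis and cross-coupling with a group that tolerates aqueous base.

Step 6
Reactants: 7 [2-allyl-3,5-bis(benzyloxy)phenoxy]triisopropylsilane; 8 vinylboronic acid pinacol ester
Product: 9 (E)-alkenyl boronate, 2-{(E)-3-[2,4-bis(benzyloxy)-6-(triisopropylsilyloxy)phenyl]prop-1-enyl}-4,4,5,5-tetramethyl-1,3,2-dioxaborolane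
Conditions: 8 (3 equiv), second-generation Grubbs catalyst (H2IMes)(PCy3)Cl2Ru=CHPh (5 mol%), CH2Cl2, 40 °C
Reagents that add atoms: none
Why: olefin cross-metathesis of an allylarene with a vinyl boronate, driven by loss of ethylene and expected to be E-selective because of the bulky boronate group.

Step 7
Reactants: 10 (+)-catechin
Product: 11 5,7,3',4'-tetra-O-benzylcatechin, (2R,3S)-5,7-bis(benzyloxy)-2-[3,4-bis(benzyloxy)phenyl]chroman-3-ol
Conditions: BnBr (4.4 equiv), K2CO3, DMF, 0 °C to rt
Reagents that add atoms: benzyl bromide, BrCc1ccccc1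
Why: Williamson benzylation of the four phenols under mild carbonate conditions that leave the secondary alcohol untouched and should avoid base-induced epimerisation at C2.

Step 8
Reactants: 11 5,7,3',4'-tetra-O-benzylcatechin
Product: 12 penta-O-benzylcatechin, (2R,3S)-3,5,7-tris(benzyloxy)-2-[3,4-bis(benzyloxy)phenyl]chromane
Conditions: NaH, BnBr, Bu4NI (cat.), DMF, 0 °C to rt
Reagents that add atoms: benzyl bromide, BrCc1ccccc1
Why: Williamson benzylation of the C3 alkoxide, safe now that no free phenol remains to open the pyran ring.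

Step 9
Reactants: 12 penta-O-benzylcatechin
Product: 13 8-bromo-penta-O-benzylcatechin
Conditions: NBS (1.0 equiv), CH2Cl2, −78 °C to rt
Reagents that add atoms: N-bromosuccinimide, O=C1CCC(=O)N1Br
Why: electrophilic aromatic bromination, for which C8 of the phloroglucinol-type ring of protected catechins is the most reactive position.

Step 10
Reactants: 9 (E)-alkenyl boronate; 13 8-bromo-penta-O-benzylcatechin
Product: 14 silyl-protected C8-alkenyl catechin, (2R,3S)-3,5,7-tris(benzyloxy)-2-[3,4-bis(benzyloxy)phenyl]-8-{(E)-3-[2,4-bis(benzyloxy)-6-(triisopropylsilyloxy)phenyl]prop-1-enyl}chromane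
Conditions: Pd(OAc)2 (5 mol%), SPhos (10 mol%), K3PO4, toluene/H2O (10:1), 80 °C
Reagents that add atoms: none
Why: Suzuki–Miyaura coupling, in which an electron-rich dialkylbiaryl phosphine should allow oxidative addition into the di-ortho-oxygenated C8–Br bond and the alkenyl group is transferred with retention of E geometry.

Step 11
Reactants: 14 silyl-protected C8-alkenyl catechin
Product: 15 free phenol, 3,5-bis(benzyloxy)-2-{(E)-3-[(2R,3S)-3,5,7-tris(benzyloxy)-2-(3,4-bis(benzyloxy)phenyl)chroman-8-yl]allyl}phenol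
Conditions: Bu4NF, AcOH, THF, 0 °C to rt
Reagents that add atoms: none
Why: fluoride-induced cleavage of the aryl silyl ether, buffered with acetic acid so that no strongly basic phenoxide can shift the skipped double bond.

Step 12
Reactants: 16 3,4-bis(benzyloxy)benzaldehyde
Product: 18 3,4-bis(benzyloxy)phenol, via 3,4-bis(benzyloxy)phenyl formate 17 (not isolated)
Conditions: mCPBA, CH2Cl2, 0 °C to rt; then K2CO3 (cat.), MeOH, rt
Reagents that add atoms: meta-chloroperbenzoic acid, OOC(=O)c1cccc(Cl)c1
Why: Baeyer–Villiger oxidation of an electron-rich benzaldehyde with aryl migration gives the formate, which is removed by transesterification with methanol.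

Step 13
Reactants: 18 3,4-bis(benzyloxy)phenol
Product: 19 3,4-bis(benzyloxy)phenyl trifluoromethanesulfonate
Conditions: Tf2O, pyridine, CH2Cl2, 0 °C
Reagents that add atoms: trifluoromethanesulfonic anhydride, O=S(=O)(OS(=O)(=O)C(F)(F)F)C(F)(F)F
Why: standard O-sulfonylation of a phenol to the aryl triflate electrophile.

Step 14
Reactants: 15 free phenol E-alkene; 19 3,4-bis(benzyloxy)phenyl trifluoromethanesulfonate
Product: 20 nona-O-benzyl ether of the target, (2S)-4,6-bis(benzyloxy)-2-{(R)-[3,4-bis(benzyloxy)phenyl][(2R,3S)-3,5,7-tris(benzyloxy)-2-(3,4-bis(benzyloxy)phenyl)chroman-8-yl]methyl}-2,3-dihydrobenzofuran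
Conditions: Pd2(dba)3 (2.5 mol%), KenPhos [2-dicyclohexylphosphino-2'-(dimethylamino)-1,1'-binaphthyl] (7.5 mol%, the enantiomer that gives the drawn configuration), LiOtBu (1.4 equiv), PhCF3, 95 °C
Reagents that add atoms: none
Why: Proposed new method: oxidative addition of triflate 19 to zerovalent palladium bearing a bulky monodentate biaryl phosphine should give a cationic arylpalladium species that binds the E alkene of 15, after which the lithium phenoxide attacks the alkene carbon next to its own CH2 from the face opposite palladium and C–C reductive elimination with retention delivers the 3,4-bis(benzyloxy)phenyl group to the carbon attached to catechin C8. The closest known reaction type is the palladium-catalysed carboalkoxylation of 2-allylphenols with aryl triflates through anti-oxypalladation, which has not been shown for an internal alkene capped by a 2,6-dioxygenated aryl group or with ligand control of the alkene face. The dihydrofuran ring closes in the 5-exo-trig mode by this anti-oxypalladation. C2 and C-alpha are created together: their relative configuration follows from stereospecific anti addition of O and aryl across the E double bond, and the absolute sense (2S, alpha-R) from the alkene face that the chiral ligand, reinforced or opposed by the resident catechin unit, lets the arylpalladium occupy, so the ligand antipode is chosen to match. The step needs 5-exo over 6-endo attack, anti over syn addition and reductive elimination ahead of beta-hydride elimination: the ortho-allylphenol tether and the twisted, di-ortho-substituted catechin ring (weak benzylic activation of the distal carbon) favour 5-exo closure, the non-coordinating triflate keeps palladium cationic so that outer-sphere attack is preferred, and the bulky electron-rich phosphine should speed C–C bond formation from the hindered benzylic alkylpalladium. Attack on the other face would give the (2R, alpha-S) diastereomer, not an enantiomer, which should be removable by chromatography.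

Step 15
Reactants: 20 nona-O-benzyl ether of the target
Product: 21 CNP0280971.2, (2S)-2-{(R)-(3,4-dihydroxyphenyl)[(2R,3S)-2-(3,4-dihydroxyphenyl)-3,5,7-trihydroxychroman-8-yl]methyl}-2,3-dihydrobenzofuran-4,6-diol
Conditions: H2 (1 atm), Pd(OH)2/C, THF/MeOH (1:1), rt; filtration and concentration under argon
Reagents that add atoms: none
Why: catalytic hydrogenolysis of the nine benzyl ethers, under which the aryl alkyl ether bonds of the dihydrofuran and pyran rings and all four stereocentres should be unaffected.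

**Compound list**
1 | phloroglucinol | Oc1cc(O)cc(O)c1 | starting material
2 | 1,3,5-tris(benzyloxy)benzene | c1ccc(COc2cc(OCc3ccccc3)cc(OCc3ccccc3)c2)cc1 | intermediate
3 | 3,5-bis(benzyloxy)phenol | Oc1cc(OCc2ccccc2)cc(OCc2ccccc2)c1 | intermediate
4 | allyl bromide | C=CCBr | starting material
5 | 1-(allyloxy)-3,5-bis(benzyloxy)benzene | C=CCOc1cc(OCc2ccccc2)cc(OCc2ccccc2)c1 | intermediate
6 | 2-allyl-3,5-bis(benzyloxy)phenol | C=CCc1c(O)cc(OCc2ccccc2)cc1OCc1ccccc1 | intermediate
7 | [2-allyl-3,5-bis(benzyloxy)phenoxy]triisopropylsilane | C=CCc1c(O[Si](C(C)C)(C(C)C)C(C)C)cc(OCc2ccccc2)cc1OCc1ccccc1 | intermediate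
8 | vinylboronic acid pinacol ester | C=CB1OC(C)(C)C(C)(C)O1 | starting material
9 | 2-{(E)-3-[2,4-bis(benzyloxy)-6-(triisopropylsilyloxy)phenyl]prop-1-enyl}-4,4,5,5-tetramethyl-1,3,2-dioxaborolane | CC(C)[Si](C(C)C)(C(C)C)Oc1cc(OCc2ccccc2)cc(OCc2ccccc2)c1C/C=C/B1OC(C)(C)C(C)(C)O1 | intermediate
10 | (+)-catechin, (2R,3S) | O[C@H]1Cc2c(O)cc(O)cc2O[C@@H]1c1ccc(O)c(O)c1 | starting material
11 | 5,7,3',4'-tetra-O-benzylcatechin, (2R,3S) | O[C@H]1Cc2c(OCc3ccccc3)cc(OCc3ccccc3)cc2O[C@@H]1c1ccc(OCc2ccccc2)c(OCc2ccccc2)c1 | intermediate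
12 | penta-O-benzylcatechin, (2R,3S) | c1ccc(CO[C@H]2Cc3c(OCc4ccccc4)cc(OCc4ccccc4)cc3O[C@@H]2c2ccc(OCc3ccccc3)c(OCc3ccccc3)c2)cc1 | intermediate
13 | 8-bromo-penta-O-benzylcatechin, (2R,3S) | Brc1c(OCc2ccccc2)cc(OCc2ccccc2)c2c1O[C@H](c1ccc(OCc3ccccc3)c(OCc3ccccc3)c1)[C@@H](OCc1ccccc1)C2 | intermediate
14 | (2R,3S)-3,5,7-tris(benzyloxy)-2-[3,4-bis(benzyloxy)phenyl]-8-{(E)-3-[2,4-bis(benzyloxy)-6-(triisopropylsilyloxy)phenyl]prop-1-enyl}chromane | CC(C)[Si](C(C)C)(C(C)C)Oc1cc(OCc2ccccc2)cc(OCc2ccccc2)c1C/C=C/c1c(OCc2ccccc2)cc(OCc2ccccc2)c2c1O[C@H](c1ccc(OCc3ccccc3)c(OCc3ccccc3)c1)[C@@H](OCc1ccccc1)C2 | intermediate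
15 | 3,5-bis(benzyloxy)-2-{(E)-3-[(2R,3S)-3,5,7-tris(benzyloxy)-2-(3,4-bis(benzyloxy)phenyl)chroman-8-yl]allyl}phenol | Oc1cc(OCc2ccccc2)cc(OCc2ccccc2)c1C/C=C/c1c(OCc2ccccc2)cc(OCc2ccccc2)c2c1O[C@H](c1ccc(OCc3ccccc3)c(OCc3ccccc3)c1)[C@@H](OCc1ccccc1)C2 | intermediate
16 | 3,4-bis(benzyloxy)benzaldehyde | O=Cc1ccc(OCc2ccccc2)c(OCc2ccccc2)c1 | starting material
17 | 3,4-bis(benzyloxy)phenyl formate | O=COc1ccc(OCc2ccccc2)c(OCc2ccccc2)c1 | intermediate
18 | 3,4-bis(benzyloxy)phenol | Oc1ccc(OCc2ccccc2)c(OCc2ccccc2)c1 | intermediate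
19 | 3,4-bis(benzyloxy)phenyl trifluoromethanesulfonate | O=S(=O)(Oc1ccc(OCc2ccccc2)c(OCc2ccccc2)c1)C(F)(F)F | intermediate
20 | nona-O-benzyl ether of the target, (2S, alpha-R, catechin 2R,3S) | C(c1ccccc1)Oc1cc(OCc3ccccc3)c2c(c1)O[C@H]([C@H](c1ccc(OCc3ccccc3)c(OCc3ccccc3)c1)c1c(OCc3ccccc3)cc(OCc3ccccc3)c3c1O[C@H](c1ccc(OCc4ccccc4)c(OCc4ccccc4)c1)[C@@H](OCc1ccccc1)C3)C2 | intermediate
21 | CNP0280971.2, (2S)-2-{(R)-(3,4-dihydroxyphenyl)[(2R,3S)-2-(3,4-dihydroxyphenyl)-3,5,7-trihydroxychroman-8-yl]methyl}-2,3-dihydrobenzofuran-4,6-diol | Oc1cc(O)c2c(c1)O[C@H]([C@H](c1ccc(O)c(O)c1)c1c(O)cc(O)c3c1O[C@H](c1ccc(O)c(O)c1)[C@@H](O)C3)C2 | target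

**Count**
Total steps: 15. Longest linear sequence: 10 steps (steps 1–6, 10, 11, 14, 15).

**Steps most likely to fail**

1. Step 14 (proposed new method). Possible failures are 6-endo closure to a chroman, beta-hydride elimination or Heck-type arylation in place of C–C reductive elimination, O-arylation of the phenol by the triflate, base-induced migration of the double bond, and poor selection of the alkene face. The fallback uses known chemistry, sets out from 9, 19 and 12, and returns at 20. Suzuki–Miyaura coupling of boronate 9 with triflate 19 (Pd(OAc)2, SPhos, K3PO4, toluene/H2O) should give the E-1,3-diarylpropene F1. Shi epoxidation (D-fructose-derived ketone, KHSO5, K2CO3 buffer, MeCN/dimethoxymethane/H2O, 0 °C) should convert it to the (2R,3R)-trans-epoxide F2. Bu4NF in THF then frees the epoxy phenol F3, whose phenoxide opens the oxirane at the homobenzylic carbon (5-exo-tet, inversion) to the dihydrobenzofuranyl carbinol F4, in which C2 is already S. Ionisation of F4 with Me3SiOTf in CH2Cl2 at −78 °C in the presence of penta-O-benzylcatechin 12 (Friedel–Crafts alkylation at C8, the site that is also brominated in step 9) would give 20 together with its C-alpha epimer, to be separated by chromatography.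

2. Step 10. Possible failures are slow oxidative addition at the di-ortho-oxygenated bromide, protodeboronation of the alkenyl boronate, and palladium hydride migration of the double bond. The fallback sets out from 7 and 13 and returns at 14. Hydroboration of 7 with 9-borabicyclo[3.3.1]nonane gives the B-alkyl borane F5, which is oxidised in the same flask (NaBO3·4H2O) to the primary alcohol F6. Dess–Martin oxidation gives the aldehyde F7. Bromine–lithium exchange on 13 (n-BuLi, THF, −78 °C) gives the 8-lithio species F8, which adds to F7 to give the carbinol F9 as both epimers. Dehydration with Burgess reagent (toluene, 50 °C) can eliminate in one direction only and, through conjugation with the catechin ring, should give the E alkene 14.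

3. Step 6. Possible failures are ruthenium hydride isomerisation of the allylarene to the styrene, incomplete E selectivity, and homodimerisation. The fallback sets out from 7 and returns at 9. Dihydroxylation and periodate cleavage in one flask (OsO4 cat., NaIO4, 2,6-lutidine, dioxane/H2O) pass through the diol F10 to the arylacetaldehyde F11. Takai-type boron olefination (CrCl2, Cl2CHB(pin), LiI, THF, rt) should then give the E-alkenyl boronate 9.

**Further compounds**
F1 | step 14 | (E)-1-[3,4-bis(benzyloxy)phenyl]-3-[2,4-bis(benzyloxy)-6-(triisopropylsilyloxy)phenyl]prop-1-ene | CC(C)[Si](C(C)C)(C(C)C)Oc1cc(OCc2ccccc2)cc(OCc2ccccc2)c1C/C=C/c1ccc(OCc2ccccc2)c(OCc2ccccc2)c1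
F2 | step 14 | (2R,3R)-2-[3,4-bis(benzyloxy)phenyl]-3-[2,4-bis(benzyloxy)-6-(triisopropylsilyloxy)benzyl]oxirane | CC(C)[Si](C(C)C)(C(C)C)Oc1cc(OCc2ccccc2)cc(OCc2ccccc2)c1C[C@H]1O[C@@H]1c1ccc(OCc2ccccc2)c(OCc2ccccc2)c1
F3 | step 14 | 3,5-bis(benzyloxy)-2-{[(2R,3R)-3-(3,4-bis(benzyloxy)phenyl)oxiran-2-yl]methyl}phenol (not isolated) | Oc1cc(OCc2ccccc2)cc(OCc2ccccc2)c1C[C@H]1O[C@@H]1c1ccc(OCc2ccccc2)c(OCc2ccccc2)c1
F4 | step 14 | (R)-[(2S)-4,6-bis(benzyloxy)-2,3-dihydrobenzofuran-2-yl][3,4-bis(benzyloxy)phenyl]methanol | C(c1ccccc1)Oc1cc(OCc3ccccc3)c2c(c1)O[C@H]([C@H](O)c1ccc(OCc3ccccc3)c(OCc3ccccc3)c1)C2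
F5 | step 10 | 9-{3-[2,4-bis(benzyloxy)-6-(triisopropylsilyloxy)phenyl]propyl}-9-borabicyclo[3.3.1]nonane (not isolated) | CC(C)[Si](C(C)C)(C(C)C)Oc1cc(OCc2ccccc2)cc(OCc2ccccc2)c1CCCB1C2CCCC1CCC2
F6 | step 10 | 3-[2,4-bis(benzyloxy)-6-(triisopropylsilyloxy)phenyl]propan-1-ol | CC(C)[Si](C(C)C)(C(C)C)Oc1cc(OCc2ccccc2)cc(OCc2ccccc2)c1CCCO
F7 | step 10 | 3-[2,4-bis(benzyloxy)-6-(triisopropylsilyloxy)phenyl]propanal | CC(C)[Si](C(C)C)(C(C)C)Oc1cc(OCc2ccccc2)cc(OCc2ccccc2)c1CCC=O
F8 | step 10 | 8-lithio-penta-O-benzylcatechin, (2R,3S) (not isolated) | [Li]c1c(OCc2ccccc2)cc(OCc2ccccc2)c2c1O[C@H](c1ccc(OCc3ccccc3)c(OCc3ccccc3)c1)[C@@H](OCc1ccccc1)C2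
F9 | step 10 | 3-[2,4-bis(benzyloxy)-6-(triisopropylsilyloxy)phenyl]-1-[(2R,3S)-3,5,7-tris(benzyloxy)-2-(3,4-bis(benzyloxy)phenyl)chroman-8-yl]propan-1-ol, both carbinol epimers | CC(C)[Si](C(C)C)(C(C)C)Oc1cc(OCc2ccccc2)cc(OCc2ccccc2)c1CCC(O)c1c(OCc2ccccc2)cc(OCc2ccccc2)c2c1O[C@H](c1ccc(OCc3ccccc3)c(OCc3ccccc3)c1)[C@@H](OCc1ccccc1)C2
F10 | step 6 | 3-[2,4-bis(benzyloxy)-6-(triisopropylsilyloxy)phenyl]propane-1,2-diol, racemic (not isolated) | CC(C)[Si](C(C)C)(C(C)C)Oc1cc(OCc2ccccc2)cc(OCc2ccccc2)c1CC(O)CO
F11 | step 6 | [2,4-bis(benzyloxy)-6-(triisopropylsilyloxy)phenyl]acetaldehyde | CC(C)[Si](C(C)C)(C(C)C)Oc1cc(OCc2ccccc2)cc(OCc2ccccc2)c1CC=O
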